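**Plan**
- Retrosynthesis: each 4-methoxy-3-methyl-2-pyranone is cut at its lactone O1–C2 bond and its C5–C6 bond, leading back to a ring-bound CHO and methyl 2-methyl-3-oxobutanoate. The cyclobutane is then cut at the CH(CO2H)–CH(CO2H) bond, the resulting cyclopentanone at its C(=O)–CH(CO2Me) bond, and the adipate goes back through a cyclohexene to butadiene and dimethylmaleic anhydride.
- Enabling feature: the cyclobutane bond joining the two CH(CO2H) carbons. The carboxyl carbon on one of them can be the expelled ring carbonyl of a cyclopentanone whose C3 and C4 are the two methyl-bearing quaternary carbons, so this bond is made by a 1,2-shift and not by a four-membered cyclisation.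
- Forward order of rings: cyclohexene (Diels–Alder), opened to an adipate, cyclopentanone (Dieckmann), cyclobutane (Wolff contraction 5→4), then both pyranones last, grown in two directions from a dialdehyde.
- Stereochemistry: the cis quaternary pair comes from the suprafacial Diels–Alder on the cyclic anhydride. The two CH centres are set together by equilibration through the cis-fused anhydride on the methyl face.

Key step: step 7

Remark: the target SMILES describes a meso compound (mirror plane through the midpoints of the two cyclobutane bonds C1–C2 and C3–C4; both CO2H and both CH3 on one face, both pyranones on the other). No absolute control is therefore needed; chiral intermediates are racemic and drawn as one enantiomer. TBSOCH2 = (tert-butyldimethylsilyloxy)methyl.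

**Route**

Step 1
Reactants: 1 buta-1,3-diene; 2 2,3-dimethylmaleic anhydride
Product: 3 cis-1,2-dimethylcyclohex-4-ene-1,2-dicarboxylic anhydride (meso)
Conditions: 1 (excess), BHT (cat.), PhMe, sealed autoclave, 190 °C
Reagents that add atoms: none
Why: Thermal Diels–Alder cycloaddition, known for this sluggish tetrasubstituted dienophile under forcing conditions; suprafacial addition to the cyclic Z-alkene sets the two methyl-bearing quaternary carbons cis.

Step 2
Reactants: 3 cis-1,2-dimethylcyclohex-4-ene-1,2-dicarboxylic anhydride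
Product: 4 cis-(1,2-dimethylcyclohex-4-ene-1,2-diyl)dimethanol (meso)
Conditions: LiAlH4, THF, 0 °C → reflux; aq. NaOH work-up
Reagents that add atoms: none
Why: Hydride reduction of a cyclic anhydride to the 1,4-diol, which touches no stereocentre.

Step 3
Reactants: 4 cis-(1,2-dimethylcyclohex-4-ene-1,2-diyl)dimethanol
Product: 5 cis-4,5-bis(TBSOCH2)-4,5-dimethylcyclohexene (meso)
Conditions: TBSCl, imidazole, DMF, rt
Reagents that add atoms: tert-butyldimethylsilyl chloride, CC(C)(C)[Si](C)(C)Cl
Why: Standard silylation of primary (neopentyl) alcohols; the bulky, freely rotating silyloxymethyl groups later provide the steric bias for step 9.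

Step 4
Reactants: 5 cis-4,5-bis(TBSOCH2)-4,5-dimethylcyclohexene
Product: 6 dimethyl meso-3,4-bis(TBSOCH2)-3,4-dimethylhexanedioate
Conditions: O3, NaOH/MeOH, CH2Cl2, −78 °C
Reagents that add atoms: ozone, [O-][O+]=O; methanol, CO
Why: Ozonolysis in methanolic sodium hydroxide oxidises both alkene carbons directly to methyl esters (dehydration of the methoxy hydroperoxide and ozone oxidation of the hemiacetal), leaving silyl ethers and quaternary centres untouched.

Step 5
Reactants: 6 dimethyl meso-3,4-bis(TBSOCH2)-3,4-dimethylhexanedioate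
Product: 7 methyl 4,5-bis(TBSOCH2)-4,5-dimethyl-2-oxocyclopentane-1-carboxylate (racemic)
Conditions: t-BuOK, THF, 0 °C → rt; cold 1 M HCl
Reagents that add atoms: none
Why: Dieckmann condensation to the five-membered β-keto ester, helped by the gem-disubstitution at both quaternary carbons and driven by enolate formation; C1 is labile and should settle with CO2Me trans to the neighbouring silyloxymethyl group.

Step 6
Reactants: 7 methyl 4,5-bis(TBSOCH2)-4,5-dimethyl-2-oxocyclopentane-1-carboxylate
Product: 10 methyl 3-diazo-4,5-bis(TBSOCH2)-4,5-dimethyl-2-oxocyclopentane-1-carboxylate, via dilithium dianion of the keto ester 8 (not isolated), via 3-trifluoroacetyl keto ester 9 (not isolated)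
Conditions: LDA (2.2 equiv), THF, −78 → 0 °C; CF3CO2CH2CF3, −78 °C; cold 1 M HCl work-up, crude used directly; p-ABSA, Et3N, H2O (1 equiv), MeCN, rt
Reagents that add atoms: 4-acetamidobenzenesulfonyl azide, CC(=O)Nc1ccc(cc1)S(=O)(=O)N=[N+]=[N-]
Why: γ-C-Acylation of the β-keto ester dianion followed by detrifluoroacetylative (Regitz-type deacylative) diazo transfer places the diazo group on the only α-methylene (C3), because the much more acidic trifluoroacetyl diketone should react with the sulfonyl azide before the hindered C1 methine does.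

Step 7
Reactants: 10 methyl 3-diazo-4,5-bis(TBSOCH2)-4,5-dimethyl-2-oxocyclopentane-1-carboxylate
Product: 12 dimethyl 3,4-bis(TBSOCH2)-3,4-dimethylcyclobutane-1,2-dicarboxylate (C2 epimers), via cyclobutyl ketene 11 (not isolated)
Conditions: hν (365 nm LEDs, Pyrex), degassed MeOH (0.02 M), 0–20 °C
Reagents that add atoms: methanol, CO
Why: Excitation of the α-diazo ketone expels N2 and, because the ring holds the diazo and carbonyl groups s-cis, the ester-bearing ring carbon C1 shifts from the carbonyl carbon C2 to the diazo carbon C3 in concert, giving ketene 11, which methanol traps as the second methyl ester. The closest known reaction type is the photochemical Wolff ring contraction of 2-diazocyclopentanones to cyclobutanecarboxylic esters. The cyclobutane closes by this 1,2-carbon shift (ring contraction 5→4, new C1–C3 bond) and not by a cyclisation. The migrating carbon keeps the configuration it has in the reacting epimer of 10 (suprafacial shift with retention), the new CH(CO2Me) centre arises by unselective C-protonation of the ester enol formed from 11 and methanol and is left for step 9 to correct, and the two quaternary centres are spectators. The step needs carbon migration to outrun carbene O–H insertion and 1,2-shifts from the neighbouring quaternary carbon; the locked s-cis geometry, the absence of any hydrogen on C4 and the fact that C1 is the only migratable group on the carbonyl secure this.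

Step 8
Reactants: 12 dimethyl 3,4-bis(TBSOCH2)-3,4-dimethylcyclobutane-1,2-dicarboxylate
Product: 13 3,4-bis(TBSOCH2)-3,4-dimethylcyclobutane-1,2-dicarboxylic acid (C1/C2 stereoisomer mixture)
Conditions: LiOH, THF/MeOH/H2O, 60 °C; then 1 M HCl to pH 3, 0 °C
Reagents that add atoms: lithium hydroxide, [Li+].[OH-]
Why: Ester saponification, which neopentyl TBS ethers tolerate; any base epimerisation of the CH centres is irrelevant because step 9 resets both.

Step 9
Reactants: 13 3,4-bis(TBSOCH2)-3,4-dimethylcyclobutane-1,2-dicarboxylic acid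
Product: 14 6,7-bis(TBSOCH2)-6,7-dimethyl-3-oxabicyclo[3.2.0]heptane-2,4-dione with the anhydride ring cis to both methyls (meso)
Conditions: Ac2O, NaOAc (0.5 equiv), 120 °C
Reagents that add atoms: none
Why: Dehydrative anhydride formation through mixed anhydrides: only a cis-diacid can close the bicyclic anhydride, acetate-mediated enolisation equilibrates both α-centres, and the ring should settle syn to the two methyls and away from the bulkier silyloxymethyl groups, which sets both CH stereocentres under thermodynamic control (the other face isomer can be resubjected).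

Step 10
Reactants: 14 anhydride (ring cis to both methyls)
Product: 16 di-tert-butyl 3,4-bis(TBSOCH2)-3,4-dimethylcyclobutane-1,2-dicarboxylate (esters cis to both methyls; meso), via cis-diacid 15 (not isolated)
Conditions: H2O, DMAP (cat.), THF, 40 °C; evaporate, PhMe azeotrope; then t-BuOC(=N-i-Pr)NH-i-Pr, CH2Cl2, rt
Reagents that add atoms: water, O; O-tert-butyl-N,N'-diisopropylisourea, CC(C)NC(=NC(C)C)OC(C)(C)C
Why: Anhydride hydrolysis followed by O-alkylation of the carboxylic acids with the isourea, which involves no acyl activation and so neither re-closes the anhydride nor epimerises the CH centres, and gives esters that survive the basic steps ahead and leave under acid.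

Step 11
Reactants: 16 di-tert-butyl 3,4-bis(TBSOCH2)-3,4-dimethylcyclobutane-1,2-dicarboxylate
Product: 17 di-tert-butyl 3,4-bis(hydroxymethyl)-3,4-dimethylcyclobutane-1,2-dicarboxylate (meso)
Conditions: HF·pyridine, pyridine, THF, 0 °C → rt
Reagents that add atoms: none
Why: Fluoride desilylation; the hydroxymethyl groups are trans to the vicinal esters, so lactonisation would need a trans-fused bicyclo[3.2.0] lactone and should not occur.

Step 12
Reactants: 17 di-tert-butyl 3,4-bis(hydroxymethyl)-3,4-dimethylcyclobutane-1,2-dicarboxylate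
Product: 18 di-tert-butyl 3,4-diformyl-3,4-dimethylcyclobutane-1,2-dicarboxylate (meso)
Conditions: (COCl)2, DMSO, CH2Cl2, −78 °C; Et3N, −78 → 0 °C; used crude
Reagents that add atoms: none
Why: Swern oxidation activates both primary alcohols before base is added and should therefore give the non-enolisable dialdehyde without passing through a lactol or lactone.

Step 13
Reactants: 18 di-tert-butyl 3,4-diformyl-3,4-dimethylcyclobutane-1,2-dicarboxylate; 19 methyl 2-methyl-3-oxobutanoate
Product: 21 di-tert-butyl 3,4-bis(1-hydroxy-5-methoxy-4-methyl-3,5-dioxopentyl)-3,4-dimethylcyclobutane-1,2-dicarboxylate (side-chain centres mixed), via dilithium dianion of the acetoacetate 20 (not isolated)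
Conditions: 19 (6 equiv), LDA (11.8 equiv), THF, −78 → 0 °C; then 18, −78 → −20 °C; aq. NH4Cl
Reagents that add atoms: none
Why: γ-Aldol addition of a β-keto ester dianion to non-enolisable aldehydes; the excess of dianion and warming to −20 °C should let the lactolate formed after the first addition reopen so that both arms react, and the new carbinol and C2 centres are erased in steps 14 and 15.

Step 14
Reactants: 21 bis(δ-hydroxy-β-keto ester)
Product: 22 di-tert-butyl 3,4-bis(5-methoxy-4-methyl-3,5-dioxopentanoyl)-3,4-dimethylcyclobutane-1,2-dicarboxylate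
Conditions: Dess–Martin periodinane, NaHCO3, CH2Cl2, 0 °C → rt
Reagents that add atoms: none
Why: Dess–Martin oxidation of both secondary alcohols to the 3,5-diketo esters under buffered conditions that do not touch the ring CH centres.

Step 15
Reactants: 22 bis(3,5-diketo ester)
Product: 23 di-tert-butyl 3,4-bis(4-hydroxy-3-methyl-2-oxo-2H-pyran-6-yl)-3,4-dimethylcyclobutane-1,2-dicarboxylate (meso)
Conditions: DBU, PhMe, 60 °C; dilute HCl work-up
Reagents that add atoms: none
Why: Base-mediated lactonisation of each diketo ester enolate onto its methyl ester (6-exo-trig acyl substitution) gives the aromatic 4-hydroxy-2-pyranone, and DBU is too weak to epimerise the tert-butyl ester α-centres.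

Step 16
Reactants: 23 bis(4-hydroxy-2-pyranone)
Product: 24 di-tert-butyl 3,4-bis(4-methoxy-3-methyl-2-oxo-2H-pyran-6-yl)-3,4-dimethylcyclobutane-1,2-dicarboxylate (meso)
Conditions: Me2SO4, K2CO3, acetone, reflux
Reagents that add atoms: dimethyl sulfate, COS(=O)(=O)OC
Why: O-Methylation of 4-hydroxy-2-pyranones under carbonate conditions is the standard way to the 4-methoxy-2-pyranone (α-pyrone) ether.

Step 17
Reactants: 24 bis(4-methoxy-2-pyranone) di-tert-butyl ester
Product: 25 3,4-bis(4-methoxy-3-methyl-2-oxo-2H-pyran-6-yl)-3,4-dimethylcyclobutane-1,2-dicarboxylic acid (target)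
Conditions: TFA/CH2Cl2, 0 °C → rt
Reagents that add atoms: none
Why: Acidolysis of tert-butyl esters (E1 loss of isobutene) frees the diacid without base, so neither the cis CH centres nor the pyranones are disturbed.

**Compound list**

1 | buta-1,3-diene | C=CC=C | starting material
2 | 2,3-dimethylmaleic anhydride | CC1=C(C)C(=O)OC1=O | starting material
3 | cis-1,2-dimethylcyclohex-4-ene-1,2-dicarboxylic anhydride (meso) | C[C@]12CC=CC[C@@]1(C)C(=O)OC2=O | intermediate
4 | cis-(1,2-dimethylcyclohex-4-ene-1,2-diyl)dimethanol (meso) | C[C@]1(CO)CC=CC[C@@]1(C)CO | intermediate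
5 | cis-4,5-bis(TBSOCH2)-4,5-dimethylcyclohexene (meso) | C[C@]1(CO[Si](C)(C)C(C)(C)C)CC=CC[C@@]1(C)CO[Si](C)(C)C(C)(C)C | intermediate
6 | dimethyl meso-(3R,4S)-3,4-bis(TBSOCH2)-3,4-dimethylhexanedioate | COC(=O)C[C@](C)(CO[Si](C)(C)C(C)(C)C)[C@](C)(CO[Si](C)(C)C(C)(C)C)CC(=O)OC | intermediate
7 | methyl 4,5-bis(TBSOCH2)-4,5-dimethyl-2-oxocyclopentane-1-carboxylate (racemic; 4,5-methyls cis; labile C1 drawn with CO2Me cis to the methyls) | COC(=O)[C@H]1C(=O)C[C@](C)(CO[Si](C)(C)C(C)(C)C)[C@]1(C)CO[Si](C)(C)C(C)(C)C | intermediate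
8 | dilithium dianion of 7 (C1 ester enolate and C2–C3 ketone enolate) | [Li+].[Li+].COC([O-])=C1C([O-])=C[C@](C)(CO[Si](C)(C)C(C)(C)C)[C@]1(C)CO[Si](C)(C)C(C)(C)C | intermediate
9 | methyl 4,5-bis(TBSOCH2)-4,5-dimethyl-2-oxo-3-(trifluoroacetyl)cyclopentane-1-carboxylate (enolised; C3 undefined) | COC(=O)[C@H]1C(=O)C(C(=O)C(F)(F)F)[C@](C)(CO[Si](C)(C)C(C)(C)C)[C@]1(C)CO[Si](C)(C)C(C)(C)C | intermediate
10 | methyl 3-diazo-4,5-bis(TBSOCH2)-4,5-dimethyl-2-oxocyclopentane-1-carboxylate (racemic; methyls cis; CO2Me cis to the methyls) | COC(=O)[C@H]1C(=O)C(=[N+]=[N-])[C@](C)(CO[Si](C)(C)C(C)(C)C)[C@]1(C)CO[Si](C)(C)C(C)(C)C | intermediate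
11 | methyl 3,4-bis(TBSOCH2)-3,4-dimethyl-2-(oxomethylidene)cyclobutane-1-carboxylate (ketene) | COC(=O)[C@H]1C(=C=O)[C@](C)(CO[Si](C)(C)C(C)(C)C)[C@]1(C)CO[Si](C)(C)C(C)(C)C | intermediate
12 | dimethyl 3,4-bis(TBSOCH2)-3,4-dimethylcyclobutane-1,2-dicarboxylate (methyls cis; C1 ester cis to the methyls; C2 both epimers) | COC(=O)[C@H]1C(C(=O)OC)[C@](C)(CO[Si](C)(C)C(C)(C)C)[C@]1(C)CO[Si](C)(C)C(C)(C)C | intermediate
13 | 3,4-bis(TBSOCH2)-3,4-dimethylcyclobutane-1,2-dicarboxylic acid (methyls cis; C1/C2 stereoisomer mixture) | OC(=O)C1C(C(=O)O)[C@](C)(CO[Si](C)(C)C(C)(C)C)[C@]1(C)CO[Si](C)(C)C(C)(C)C | intermediate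
14 | 6,7-bis(TBSOCH2)-6,7-dimethyl-3-oxabicyclo[3.2.0]heptane-2,4-dione, anhydride ring cis to both methyls (meso) | CC(C)(C)[Si](C)(C)OC[C@@]1(C)[C@@H]2C(=O)OC(=O)[C@@H]2[C@@]1(C)CO[Si](C)(C)C(C)(C)C | intermediate
15 | 3,4-bis(TBSOCH2)-3,4-dimethylcyclobutane-1,2-dicarboxylic acid, both CO2H cis to both methyls (meso) | CC(C)(C)[Si](C)(C)OC[C@@]1(C)[C@H](C(=O)O)[C@H](C(=O)O)[C@@]1(C)CO[Si](C)(C)C(C)(C)C | intermediate
16 | di-tert-butyl 3,4-bis(TBSOCH2)-3,4-dimethylcyclobutane-1,2-dicarboxylate, esters cis to both methyls (meso) | CC(C)(C)[Si](C)(C)OC[C@@]1(C)[C@H](C(=O)OC(C)(C)C)[C@H](C(=O)OC(C)(C)C)[C@@]1(C)CO[Si](C)(C)C(C)(C)C | intermediate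
17 | di-tert-butyl 3,4-bis(hydroxymethyl)-3,4-dimethylcyclobutane-1,2-dicarboxylate, esters cis to both methyls (meso) | OC[C@@]1(C)[C@H](C(=O)OC(C)(C)C)[C@H](C(=O)OC(C)(C)C)[C@@]1(C)CO | intermediate
18 | di-tert-butyl 3,4-diformyl-3,4-dimethylcyclobutane-1,2-dicarboxylate, esters cis to both methyls (meso) | O=C[C@@]1(C)[C@H](C(=O)OC(C)(C)C)[C@H](C(=O)OC(C)(C)C)[C@@]1(C)C=O | intermediate
19 | methyl 2-methyl-3-oxobutanoate | COC(=O)C(C)C(C)=O | starting material
20 | dilithium dianion of 19 | [Li+].[Li+].COC([O-])=C(C)C([O-])=C | intermediate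
21 | di-tert-butyl 3,4-bis(1-hydroxy-5-methoxy-4-methyl-3,5-dioxopentyl)-3,4-dimethylcyclobutane-1,2-dicarboxylate (ring as in 17; side-chain centres mixed) | COC(=O)C(C)C(=O)CC(O)[C@@]1(C)[C@H](C(=O)OC(C)(C)C)[C@H](C(=O)OC(C)(C)C)[C@@]1(C)C(O)CC(=O)C(C)C(=O)OC | intermediate
22 | di-tert-butyl 3,4-bis(5-methoxy-4-methyl-3,5-dioxopentanoyl)-3,4-dimethylcyclobutane-1,2-dicarboxylate (ring as in 17) | COC(=O)C(C)C(=O)CC(=O)[C@@]1(C)[C@H](C(=O)OC(C)(C)C)[C@H](C(=O)OC(C)(C)C)[C@@]1(C)C(=O)CC(=O)C(C)C(=O)OC | intermediate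
23 | di-tert-butyl 3,4-bis(4-hydroxy-3-methyl-2-oxo-2H-pyran-6-yl)-3,4-dimethylcyclobutane-1,2-dicarboxylate (meso) | Cc1c(O)cc([C@@]2(C)[C@H](C(=O)OC(C)(C)C)[C@H](C(=O)OC(C)(C)C)[C@@]2(C)c2cc(O)c(C)c(=O)o2)oc1=O | intermediate
24 | di-tert-butyl 3,4-bis(4-methoxy-3-methyl-2-oxo-2H-pyran-6-yl)-3,4-dimethylcyclobutane-1,2-dicarboxylate (meso) | COc1cc([C@@]2(C)[C@H](C(=O)OC(C)(C)C)[C@H](C(=O)OC(C)(C)C)[C@@]2(C)c2cc(OC)c(C)c(=O)o2)oc(=O)c1C | intermediate
25 | 3,4-bis(4-methoxy-3-methyl-2-oxo-2H-pyran-6-yl)-3,4-dimethylcyclobutane-1,2-dicarboxylic acid, CO2H groups cis to each other and to both methyls, pyranones on the other face (CNP0574758.1) | COc1cc([C@@]2(C)[C@H](C(=O)O)[C@H](C(=O)O)[C@@]2(C)c2cc(OC)c(C)c(=O)o2)oc(=O)c1C | target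

**Totals**

Total step count: 17. Longest linear sequence: 17 steps (1 and 2 to 25); 19 enters at step 13 as purchased.

**Steps most likely to fail**

Step 6. The sulfonyl azide may attack the enolate of the β-keto ester methine at C1 (azo transfer with ring cleavage) instead of the trifluoroacetylated C3, or the γ-acylation of the dianion may stay incomplete. The fallback sets out from 7 and blocks C1 first. Sulfenylation with N-(phenylsulfanyl)succinimide and Et3N in CH2Cl2 should give methyl 4,5-bis(TBSOCH2)-4,5-dimethyl-2-oxo-1-(phenylsulfanyl)cyclopentane-1-carboxylate F1, which has no acidic methine. Its ketone enolate (LiHMDS, THF, −78 °C) is trifluoroacetylated with CF3CO2CH2CF3 to the 3-trifluoroacetyl ketone F2, and p-ABSA/Et3N/H2O in MeCN converts this into methyl 3-diazo-4,5-bis(TBSOCH2)-4,5-dimethyl-2-oxo-1-(phenylsulfanyl)cyclopentane-1-carboxylate F3. Irradiation in methanol as in step 7 contracts the ring by the same 1,2-shift to dimethyl 3,4-bis(TBSOCH2)-3,4-dimethyl-1-(phenylsulfanyl)cyclobutane-1,2-dicarboxylate F4. Radical desulfurisation (Bu3SnH, AIBN, PhH, 80 °C) then comes back to 12 as a CH-epimer mixture, which step 9 accepts.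

Step 9. The thermodynamic preference between the two cis-anhydrides (ring syn to the methyls versus syn to the silyloxymethyl groups) may be too small, or the silyl ethers may be acetolysed in hot acetic anhydride. The fallback replaces thermodynamic by directed kinetic control and sets out from 13. Esterification with O-tert-butyl-N,N'-diisopropylisourea gives di-tert-butyl 3,4-bis(TBSOCH2)-3,4-dimethylcyclobutane-1,2-dicarboxylate as a stereoisomer mixture F5. Double deprotonation with LDA and oxidation of the bis-enolate with iodine erases both CH centres and should give di-tert-butyl 3,4-bis(TBSOCH2)-3,4-dimethylcyclobut-1-ene-1,2-dicarboxylate F6. HF·pyridine frees di-tert-butyl 3,4-bis(hydroxymethyl)-3,4-dimethylcyclobut-1-ene-1,2-dicarboxylate F7. Hydrogenation with [Ir(cod)(PCy3)(py)]PF6 in CH2Cl2, directed by the two homoallylic hydroxyl groups, delivers both hydrogens from the hydroxymethyl face and so returns to 17 with the esters on the methyl face.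

Step 13. The addition may stop after one arm, because the first alkoxide can close onto the neighbouring aldehyde as a lactolate, and the second, very hindered aldehyde may react sluggishly with the basic dianion. The fallback avoids alkoxide intermediates and sets out from 18. Tin(II) chloride-catalysed Roskamp homologation in CH2Cl2 with methyl 4-diazo-2-methyl-3-oxobutanoate F8 (made from the acid chloride of methyl hydrogen methylmalonate and trimethylsilyldiazomethane) adds the diazo carbon to each Lewis-acid-bound aldehyde. A 1,2-hydride shift with loss of nitrogen then gives the 1,3-diketone directly, so the route is rejoined at 22, bypassing 21 and step 14.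

**Further compounds**

F1 | step 6 | methyl 4,5-bis(TBSOCH2)-4,5-dimethyl-2-oxo-1-(phenylsulfanyl)cyclopentane-1-carboxylate (methyls cis; C1 undefined) | COC(=O)C1(Sc2ccccc2)C(=O)C[C@](C)(CO[Si](C)(C)C(C)(C)C)[C@]1(C)CO[Si](C)(C)C(C)(C)C
F2 | step 6 | methyl 4,5-bis(TBSOCH2)-4,5-dimethyl-2-oxo-1-(phenylsulfanyl)-3-(trifluoroacetyl)cyclopentane-1-carboxylate | COC(=O)C1(Sc2ccccc2)C(=O)C(C(=O)C(F)(F)F)[C@](C)(CO[Si](C)(C)C(C)(C)C)[C@]1(C)CO[Si](C)(C)C(C)(C)C
F3 | step 6 | methyl 3-diazo-4,5-bis(TBSOCH2)-4,5-dimethyl-2-oxo-1-(phenylsulfanyl)cyclopentane-1-carboxylate | COC(=O)C1(Sc2ccccc2)C(=O)C(=[N+]=[N-])[C@](C)(CO[Si](C)(C)C(C)(C)C)[C@]1(C)CO[Si](C)(C)C(C)(C)C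
F4 | step 6 | dimethyl 3,4-bis(TBSOCH2)-3,4-dimethyl-1-(phenylsulfanyl)cyclobutane-1,2-dicarboxylate (methyls cis; C1/C2 undefined) | COC(=O)C1(Sc2ccccc2)C(C(=O)OC)[C@](C)(CO[Si](C)(C)C(C)(C)C)[C@]1(C)CO[Si](C)(C)C(C)(C)C
F5 | step 9 | di-tert-butyl 3,4-bis(TBSOCH2)-3,4-dimethylcyclobutane-1,2-dicarboxylate (methyls cis; C1/C2 stereoisomer mixture) | CC(C)(C)OC(=O)C1C(C(=O)OC(C)(C)C)[C@](C)(CO[Si](C)(C)C(C)(C)C)[C@]1(C)CO[Si](C)(C)C(C)(C)C
F6 | step 9 | di-tert-butyl 3,4-bis(TBSOCH2)-3,4-dimethylcyclobut-1-ene-1,2-dicarboxylate (methyls cis; meso) | CC(C)(C)OC(=O)C1=C(C(=O)OC(C)(C)C)[C@](C)(CO[Si](C)(C)C(C)(C)C)[C@]1(C)CO[Si](C)(C)C(C)(C)C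
F7 | step 9 | di-tert-butyl 3,4-bis(hydroxymethyl)-3,4-dimethylcyclobut-1-ene-1,2-dicarboxylate (methyls cis; meso) | CC(C)(C)OC(=O)C1=C(C(=O)OC(C)(C)C)[C@](C)(CO)[C@]1(C)CO
F8 | step 13 | methyl 4-diazo-2-methyl-3-oxobutanoate | COC(=O)C(C)C(=O)C=[N+]=[N-]
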